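Retrosynthetic overview
1. Target (cladiellin-type locants C1–C16): cyclohexane C1/C10–C14, oxolane O–C2–C1–C10–C9, oxonane O–C2…C9, and a seven-membered lactone C3–O–C16(=O)–C15–C14–C1–C2.
2. End game: C6–OMe/C7–OH from syn-dihydroxylation of an E C6=C7 alkene and O-methylation; lactone from acylation of the C3 hydroxyl by a C16 acid whose C15 centre comes from asymmetric hydrogenation of an acrylic acid.
3. Cyclohexane from a Diels–Alder reaction of a C1=C10–C11(OEt)=C12 diene (made from a C10 ketone) with methyl vinyl ketone (C13–C15); C11 from MeMgBr addition to the C11 ketone.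
4. Key disconnection: the ether oxygen that bridges C2 and C9 across the ten-membered carbocycle C1–C10, with C9 lying between a C10 carbonyl and the C8 methylene and with C6=C7 next to C8, is the retron of a [2,3] shift of an allyl oxonium ylide. O–C9 and C8–C9 form and O–C6 breaks, so the oxolane, the oxonene and the carbocycle all come from a 2,6-cis oxane (O, C2–C6) carrying a diazoacetonyl arm on C2 and an isopropenyl group on C6.
5. Oxane from (S)-linalool (C1–C8, C3 centre) by Shi epoxidation (C6), epoxide-to-allylic-alcohol isomerisation and Pd oxycarbonylation (C2, C10). Ring order: oxane; oxolanone + oxonene + carbocycle (key step); cyclohexene; lactone.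

Key step: step 7

Remark (assumption): (S)-(+)-linalool and the enantiomer of the D-fructose-derived Shi ketone are taken as commercial materials of high enantiomeric purity. The locants of the overview are used for all intermediates.

Step 1
Reactants: 1 (S)-(+)-linalool
Product: 2 (S)-linalool tert-butyldimethylsilyl ether
Conditions: TBSOTf, 2,6-lutidine, CH2Cl2, 0 °C to rt
Reagents that add atoms: tert-butyldimethylsilyl trifluoromethanesulfonate, CC(C)(C)[Si](C)(C)OS(=O)(=O)C(F)(F)F
Why: Silyl ether formation with a silyl triflate and a hindered base protects the tertiary C3 oxygen for the whole sequence without touching the C3 stereocentre taken from linalool.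

Step 2
Reactants: 2 (S)-linalool tert-butyldimethylsilyl ether
Product: 3 (3S,6S)-6,7-epoxide of 2
Conditions: enantiomer of the D-fructose-derived Shi ketone (0.3 equiv), KHSO5 (as Oxone), K2CO3, Bu4NHSO4, MeCN/CH2(OMe)2/aq. Na2B4O7 buffer, 0 °C
Reagents that add atoms: potassium peroxymonosulfate (oxygen passed on through the catalyst-derived dioxirane), OOS(=O)(=O)[O-].[K+]
Why: Shi asymmetric epoxidation (chiral dioxirane, spiro transition state) attacks the electron-rich trisubstituted 6,7-alkene and leaves the vinyl group, and the catalyst enantiomer (the antipode of the one that gives R) should set C6 as S.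

Step 3
Reactants: 3 (3S,6S)-6,7-epoxide of 2
Product: 4 (3S,6S)-6-(tert-butyldimethylsilyloxy)-2,6-dimethylocta-1,7-dien-3-ol
Conditions: Al(OiPr)3, toluene, 110 °C; aqueous work-up
Reagents that add atoms: none
Why: Aluminium alkoxide-mediated epoxide-to-allylic-alcohol isomerisation opens the epoxide at the tertiary C7 while a methyl proton is removed, so the C6–O bond keeps its configuration and the isopropenyl group needed for the [2,3] shift appears.

Step 4
Reactants: 4 (3S,6S)-6-(tert-butyldimethylsilyloxy)-2,6-dimethylocta-1,7-dien-3-ol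
Product: 5 methyl 2-[(2S,3S,6S)-3-(tert-butyldimethylsilyloxy)-3-methyl-6-(prop-1-en-2-yl)oxan-2-yl]acetate
Conditions: PdCl2 (10 mol%), CuCl2 (3 equiv), NaOAc, CO (1 atm), MeOH, rt
Reagents that add atoms: carbon monoxide, [C-]#[O+]; methanol, CO
Why: Semmelhack alkoxycarbonylation (intramolecular oxypalladation of the vinyl group by the C6 hydroxyl, CO insertion, methanolysis, CuCl2 as reoxidant) should close the oxane 6-exo through a chair with the isopropenyl and palladated methylene groups equatorial, which sets C2 cis to C6 and brings in C10 as the ester.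

Step 5
Reactants: 5 methyl 2-[(2S,3S,6S)-3-(tert-butyldimethylsilyloxy)-3-methyl-6-(prop-1-en-2-yl)oxan-2-yl]acetate
Product: 6 2-[(2S,3S,6S)-3-(tert-butyldimethylsilyloxy)-3-methyl-6-(prop-1-en-2-yl)oxan-2-yl]acetic acid
Conditions: LiOH, THF/MeOH/H2O, rt; then 1 M HCl to pH 3
Reagents that add atoms: lithium hydroxide, [Li+].[OH-]
Why: Ester saponification at room temperature should spare the tertiary silyl ether and should not trigger retro-oxa-Michael opening of the β-alkoxy ester.

Step 6
Reactants: 6 2-[(2S,3S,6S)-3-(tert-butyldimethylsilyloxy)-3-methyl-6-(prop-1-en-2-yl)oxan-2-yl]acetic acid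
Product: 8 1-diazo-3-[(2S,3S,6S)-3-(tert-butyldimethylsilyloxy)-3-methyl-6-(prop-1-en-2-yl)oxan-2-yl]propan-2-one, via mixed carbonic anhydride 7 (not isolated)
Conditions: i-BuOCOCl, Et3N, Et2O, −20 °C; then CH2N2, Et2O, 0 °C
Reagents that add atoms: diazomethane, C=[N+]=[N-]
Why: Acylation of diazomethane by a mixed carbonic anhydride (first stage of an Arndt–Eistert sequence) gives the α-diazo ketone under neutral conditions that leave the allyl ether and the silyl ether alone.

Step 7
Reactants: 8 1-diazo-3-[(2S,3S,6S)-3-(tert-butyldimethylsilyloxy)-3-methyl-6-(prop-1-en-2-yl)oxan-2-yl]propan-2-one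
Product: 10 (1S,2S,5E,8S)-2-(tert-butyldimethylsilyloxy)-2,6-dimethyl-11-oxabicyclo[6.2.1]undec-5-en-9-one, via oxonium ylide 9 (not isolated)
Conditions: Rh2(NHCOCF3)4 (2 mol%), CH2Cl2, reflux, slow addition of 8
Reagents that add atoms: none
Why: The rhodium catalyst turns the diazo ketone into an electrophilic carbenoid at C9, a lone pair of the oxane oxygen adds to it (this makes the O–C9 bond and closes the five-membered oxolan-3-one ring as the bicyclic allyl oxonium ylide 9), and the ylide undergoes a [2,3]-sigmatropic shift in which C9 bonds to the isopropenyl CH2 (C8) while O–C6 breaks and C6=C7 forms. The closest known reaction type is the metal-catalysed oxonium ylide formation/[2,3] rearrangement of cyclic allyl ethers that carry a diazo ketone arm, established for 6-alkenyl oxanes with a 3-diazo-2-oxopropyl group at C2. The oxolanone closes by attack of oxygen on the carbenoid through a five-membered transition state (favoured over the six-membered ylide at the silyl ether oxygen and over C–H insertion), whereas the oxonene and the ten-membered carbocycle are not closed end to end but arise by three-atom ring expansion of the oxane through the five-membered envelope transition state of the [2,3] shift. The new stereocentre C9 is set by C2, because the allyl group can only migrate across the face of the oxonium ring to which the C3–C5 chain holds it, which gives the cis-2,9-bridged ether; the 2,6-cis C6 centre of 8 is what puts the isopropenyl group within reach and is then lost, and C2 and C3 are carried over unchanged. The step needs ylide formation to beat cyclopropanation and C–H insertion (secured by the 1,5-relationship of carbenoid and oxygen and by the electron-poor carboxamidate ligands) and the [2,3] shift to beat a [1,2] shift (secured by the allyl group). It also needs the E geometry at C6=C7, which depends on the isopropenyl rotamer in the transition state and on the catalyst: the rhodium carboxamidate is chosen because it is expected to favour E, whereas Cu(hfacac)2 is known to favour Z.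

Step 8
Reactants: 10 (1S,2S,5E,8S)-2-(tert-butyldimethylsilyloxy)-2,6-dimethyl-11-oxabicyclo[6.2.1]undec-5-en-9-one
Product: 12 enol triflate of 10 (C1=C10 with OTf on C10), via sodium enolate 11 (not isolated)
Conditions: NaN(SiMe3)2, THF, −78 °C; then PhNTf2, −78 °C to rt
Reagents that add atoms: N-phenylbis(trifluoromethanesulfonimide), O=S(=O)(C(F)(F)F)N(c1ccccc1)S(=O)(=O)C(F)(F)F
Why: Kinetic enolisation and O-triflation take place at the C1 methylene and not at the bridgehead C9–H, whose enolate would be a strained bridgehead alkene, so C9 is not epimerised.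

Step 9
Reactants: 12 enol triflate of 10; 13 tributyl(1-ethoxyethenyl)stannane
Product: 14 2-ethoxy diene (C1=C10–C11(OEt)=C12H2 on the oxabicycle)
Conditions: Pd(PPh3)4 (5 mol%), LiCl, THF, 65 °C
Reagents that add atoms: none
Why: Stille cross-coupling (oxidative addition of zerovalent palladium to the enol triflate, chloride-assisted transmetalation, reductive elimination) installs C11 and C12 as an electron-rich diene.

Step 10
Reactants: 14 2-ethoxy diene; 15 methyl vinyl ketone
Product: 17 tricyclic enol ether methyl ketone (C14 acetyl trans to C2), via C14-epimeric cycloadduct 16 (not isolated)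
Conditions: toluene, 110 °C (sealed tube); then K2CO3, MeOH, rt
Reagents that add atoms: none
Why: In this Diels–Alder reaction the 2-ethoxy group and the C1 substituent both direct the acetyl-bearing carbon to C1, the dienophile adds to the diene face opposite the C3–C8 bridge (which sets C1), and K2CO3 then equilibrates C14 through the ketone enolate to the trans (diequatorial) isomer.

Step 11
Reactants: 17 tricyclic enol ether methyl ketone
Product: 19 terminal vinyl triflate (C15(OTf)=CH2 on C14), via potassium enolate 18 (not isolated)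
Conditions: KN(SiMe3)2, THF, −78 °C; then PhNTf2
Reagents that add atoms: N-phenylbis(trifluoromethanesulfonimide), O=S(=O)(C(F)(F)F)N(c1ccccc1)S(=O)(=O)C(F)(F)F
Why: Kinetic enolate formation and triflation: the bulky amide base removes an acetyl methyl proton in preference to the tertiary C14–H, so the terminal enol triflate forms without epimerising C14.

Step 12
Reactants: 19 terminal vinyl triflate
Product: 21 C11 ketone carrying the 2-(trimethylsilyl)ethyl acrylate at C14, via enol ether acrylate 20 (not isolated)
Conditions: Pd(OAc)2 (5 mol%), PPh3, Et3N, CO (1 atm), Me3SiCH2CH2OH, DMF, 60 °C; then 1 M HCl, THF, rt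
Reagents that add atoms: carbon monoxide, [C-]#[O+]; 2-(trimethylsilyl)ethanol, C[Si](C)(C)CCO; water, O
Why: Palladium-catalysed alkoxycarbonylation of the vinyl triflate (oxidative addition, CO insertion, alcoholysis) builds C16 as an acrylate, and the acid treatment hydrolyses the ethyl enol ether to the C11 ketone with equilibrating protonation at C10 giving the cis ring fusion (H1 and H10 cis), the only fusion the bridged oxolane takes without strain.

Step 13
Reactants: 21 C11 ketone carrying the 2-(trimethylsilyl)ethyl acrylate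
Product: 23 C11 tertiary acetate, via bromomagnesium alkoxide 22 (not isolated)
Conditions: MeMgBr, THF, −78 °C; then Ac2O, DMAP, −78 °C to rt
Reagents that add atoms: methylmagnesium bromide, C[Mg]Br; acetic anhydride, CC(=O)OC(C)=O
Why: Grignard 1,2-addition with in situ O-acylation: the ketone reacts faster than the hindered acrylate at low temperature, methyl attacks C11 from the convex face of the cis-fused bicycle (the face of H1 and H10, away from the oxolane), which sets C11, and the alkoxide is acetylated directly.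

Step 14
Reactants: 23 C11 tertiary acetate
Product: 24 C3-hydroxy acrylic acid
Conditions: Bu4NF, THF, 50 °C; then dilute HCl work-up
Reagents that add atoms: none
Why: Fluoride-mediated desilylation cleaves the 2-(trimethylsilyl)ethyl ester by β-elimination (ethene and carboxylate) and the tertiary silyl ether, while the hindered tertiary acetate should survive.

Step 15
Reactants: 24 C3-hydroxy acrylic acid
Product: 25 (15R)-hydroxy acid
Conditions: H2 (50 atm), Ru(OAc)2[(R)-BINAP] (2 mol%), MeOH, rt
Reagents that add atoms: none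
Why: Noyori-type carboxylate-directed asymmetric hydrogenation of a 2-substituted acrylic acid reduces only the conjugated alkene, with the ligand enantiomer chosen (by analogy to other 2-substituted acrylic acids) to give 15R, and leaves the isolated trisubstituted C6=C7 alkene alone.

Step 16
Reactants: 25 (15R)-hydroxy acid
Product: 27 (6E)-lactone acetate, via mixed anhydride 26 (not isolated)
Conditions: 2,4,6-trichlorobenzoyl chloride, Et3N, THF, rt; then DMAP, toluene, 80 °C
Reagents that add atoms: none
Why: Yamaguchi lactonisation: with DMAP as acyl-transfer catalyst the mixed anhydride is attacked by the C3 tertiary hydroxyl, the only free hydroxyl, which the trans arrangement of C2 and C15 on the cyclohexane holds within reach for seven-membered ring closure.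

Step 17
Reactants: 27 (6E)-lactone acetate
Product: 28 (6R,7R)-6,7-diol
Conditions: OsO4 (5 mol%), N-methylmorpholine N-oxide, acetone/H2O, 0 °C to rt
Reagents that add atoms: N-methylmorpholine N-oxide, C[N+]1([O-])CCOCC1; water, O
Why: Upjohn dihydroxylation (OsO4-catalysed syn addition): only the outer face of the E alkene in the nine-membered ring is open, so both oxygens should add from outside the ring and set C6 and C7 together in the relative configuration that syn addition to an E alkene gives, which is that of the target.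

Step 18
Reactants: 28 (6R,7R)-6,7-diol
Product: 29 target (CNP0238771.1)
Conditions: Me3OBF4, 1,8-bis(dimethylamino)naphthalene, CH2Cl2, rt
Reagents that add atoms: trimethyloxonium tetrafluoroborate, C[O+](C)C.F[B-](F)(F)F
Why: O-methylation with a trialkyloxonium salt and a non-nucleophilic base alkylates the secondary C6 hydroxyl while the tertiary C7 hydroxyl is too hindered, and the lactone, the acetate and the epimerisable C15 are never exposed to strong base.

Compound list
1 | (S)-(+)-linalool, (3S)-3,7-dimethylocta-1,6-dien-3-ol | CC(C)=CCC[C@](C)(O)C=C | starting material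
2 | (3S)-3-(tert-butyldimethylsilyloxy)-3,7-dimethylocta-1,6-diene | CC(C)=CCC[C@](C)(O[Si](C)(C)C(C)(C)C)C=C | intermediate
3 | (3S,6S)-3-(tert-butyldimethylsilyloxy)-6,7-epoxy-3,7-dimethyloct-1-ene | CC1(C)O[C@H]1CC[C@](C)(O[Si](C)(C)C(C)(C)C)C=C | intermediate
4 | (3S,6S)-6-(tert-butyldimethylsilyloxy)-2,6-dimethylocta-1,7-dien-3-ol | CC(=C)[C@@H](O)CC[C@](C)(O[Si](C)(C)C(C)(C)C)C=C | intermediate
5 | methyl 2-[(2S,3S,6S)-3-(tert-butyldimethylsilyloxy)-3-methyl-6-(prop-1-en-2-yl)oxan-2-yl]acetate (2,6-cis) | CC(=C)[C@@H]1CC[C@](C)(O[Si](C)(C)C(C)(C)C)[C@H](CC(=O)OC)O1 | intermediate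
6 | 2-[(2S,3S,6S)-3-(tert-butyldimethylsilyloxy)-3-methyl-6-(prop-1-en-2-yl)oxan-2-yl]acetic acid | CC(=C)[C@@H]1CC[C@](C)(O[Si](C)(C)C(C)(C)C)[C@H](CC(=O)O)O1 | intermediate
7 | isobutyl carbonic mixed anhydride of 6 | CC(=C)[C@@H]1CC[C@](C)(O[Si](C)(C)C(C)(C)C)[C@H](CC(=O)OC(=O)OCC(C)C)O1 | intermediate
8 | 1-diazo-3-[(2S,3S,6S)-3-(tert-butyldimethylsilyloxy)-3-methyl-6-(prop-1-en-2-yl)oxan-2-yl]propan-2-one | CC(=C)[C@@H]1CC[C@](C)(O[Si](C)(C)C(C)(C)C)[C@H](CC(=O)C=[N+]=[N-])O1 | intermediate
9 | bicyclic allyl oxonium ylide (oxane oxygen bonded to C9, 3-oxo-oxolanium ring fused at O and C2, carbanion at C9) | CC(=C)[C@@H]1CC[C@](C)(O[Si](C)(C)C(C)(C)C)[C@@H]2CC(=O)[CH-][O+]12 | intermediate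
10 | (1S,2S,5E,8S)-2-(tert-butyldimethylsilyloxy)-2,6-dimethyl-11-oxabicyclo[6.2.1]undec-5-en-9-one (2S,3S,9S,6E in target locants) | C/C1=C\CC[C@](C)(O[Si](C)(C)C(C)(C)C)[C@H]2O[C@@H](C1)C(=O)C2 | intermediate
11 | sodium enolate of 10 (C1=C10–ONa) | C/C1=C\CC[C@](C)(O[Si](C)(C)C(C)(C)C)[C@H]2O[C@@H](C1)C([O-])=C2.[Na+] | intermediate
12 | (1S,2S,5E,8S)-2-(tert-butyldimethylsilyloxy)-2,6-dimethyl-11-oxabicyclo[6.2.1]undeca-5,9-dien-9-yl trifluoromethanesulfonate | C/C1=C\CC[C@](C)(O[Si](C)(C)C(C)(C)C)[C@H]2O[C@@H](C1)C(OS(=O)(=O)C(F)(F)F)=C2 | intermediate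
13 | tributyl(1-ethoxyethenyl)stannane | CCCC[Sn](CCCC)(CCCC)C(=C)OCC | starting material
14 | 9-(1-ethoxyethenyl) analogue of 12 (diene C1=C10–C11(OEt)=C12H2) | C/C1=C\CC[C@](C)(O[Si](C)(C)C(C)(C)C)[C@H]2O[C@@H](C1)C(C(=C)OCC)=C2 | intermediate
15 | methyl vinyl ketone (but-3-en-2-one) | CC(=O)C=C | starting material
16 | C14 epimer of 17 (acetyl cis to C2, from the endo transition state) | C/C1=C\CC[C@](C)(O[Si](C)(C)C(C)(C)C)[C@H]2O[C@@H](C1)C3=C(OCC)CC[C@H](C(C)=O)[C@H]23 | intermediate
17 | tricyclic adduct: C10=C11 ethyl enol ether, acetyl on C14 trans to C2, cyclohexene on the oxolane face opposite the C3–C8 bridge, 6E | C/C1=C\CC[C@](C)(O[Si](C)(C)C(C)(C)C)[C@H]2O[C@@H](C1)C3=C(OCC)CC[C@@H](C(C)=O)[C@H]23 | intermediate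
18 | potassium enolate of 17 at the acetyl methyl group | C/C1=C\CC[C@](C)(O[Si](C)(C)C(C)(C)C)[C@H]2O[C@@H](C1)C3=C(OCC)CC[C@@H](C([O-])=C)[C@H]23.[K+] | intermediate
19 | vinyl triflate of 17 (C14–C(OTf)=CH2) | C/C1=C\CC[C@](C)(O[Si](C)(C)C(C)(C)C)[C@H]2O[C@@H](C1)C3=C(OCC)CC[C@@H](C(=C)OS(=O)(=O)C(F)(F)F)[C@H]23 | intermediate
20 | 2-(trimethylsilyl)ethyl acrylate (C14–C(=CH2)–CO2CH2CH2SiMe3) still carrying the C10=C11 enol ether | C/C1=C\CC[C@](C)(O[Si](C)(C)C(C)(C)C)[C@H]2O[C@@H](C1)C3=C(OCC)CC[C@@H](C(=C)C(=O)OCC[Si](C)(C)C)[C@H]23 | intermediate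
21 | cis-fused C11 ketone with the 2-(trimethylsilyl)ethyl acrylate on C14 (C1, C2, C3, C9, C10, C14 as in 29) | C/C1=C\CC[C@](C)(O[Si](C)(C)C(C)(C)C)[C@H]2O[C@@H](C1)[C@H]3[C@@H]2[C@@H](CCC3=O)C(=C)C(=O)OCC[Si](C)(C)C | intermediate
22 | bromomagnesium C11 alkoxide from 21 (C11 methyl on the face of H10) | C/C1=C\CC[C@](C)(O[Si](C)(C)C(C)(C)C)[C@H]2O[C@@H](C1)[C@H]3[C@@H]2[C@@H](CC[C@@]3(C)O[Mg]Br)C(=C)C(=O)OCC[Si](C)(C)C | intermediate
23 | C11 tertiary acetate (C3 silyl ether, silylethyl acrylate) | C/C1=C\CC[C@](C)(O[Si](C)(C)C(C)(C)C)[C@H]2O[C@@H](C1)[C@H]3[C@@H]2[C@@H](CC[C@@]3(C)OC(C)=O)C(=C)C(=O)OCC[Si](C)(C)C | intermediate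
24 | C3-hydroxy acrylic acid (C14–C(=CH2)–CO2H, C11 acetate) | C/C1=C\CC[C@](C)(O)[C@H]2O[C@@H](C1)[C@H]3[C@@H]2[C@@H](CC[C@@]3(C)OC(C)=O)C(=C)C(=O)O | intermediate
25 | (15R)-hydroxy acid (C14–CH(CH3)–CO2H) | C/C1=C\CC[C@](C)(O)[C@H]2O[C@@H](C1)[C@H]3[C@@H]2[C@@H](CC[C@@]3(C)OC(C)=O)[C@@H](C)C(=O)O | intermediate
26 | 2,4,6-trichlorobenzoic mixed anhydride of 25 | C/C1=C\CC[C@](C)(O)[C@H]2O[C@@H](C1)[C@H]3[C@@H]2[C@@H](CC[C@@]3(C)OC(C)=O)[C@@H](C)C(=O)OC(=O)c4c(Cl)cc(Cl)cc4Cl | intermediate
27 | (6E)-lactone acetate: 29 with C6=C7 in place of C6–OMe/C7–OH | C/C1=C\CC[C@]2(C)OC(=O)[C@H](C)[C@@H]3CC[C@@](C)(OC(C)=O)[C@@H]4[C@H]3[C@@H]2O[C@H]4C1 | intermediate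
28 | (6R,7R)-6,7-diol (6-O-demethyl 29) | O[C@@H]1CC[C@]2(C)OC(=O)[C@H](C)[C@@H]3CC[C@@](C)(OC(C)=O)[C@@H]4[C@H]3[C@@H]2O[C@H]4C[C@@]1(C)O | intermediate
29 | CNP0238771.1, (1S,2S,3S,6R,7R,9S,10R,11R,14R,15R) in the locants of the overview | CO[C@@H]1CC[C@]2(C)OC(=O)[C@H](C)[C@@H]3CC[C@@](C)(OC(C)=O)[C@@H]4[C@H]3[C@@H]2O[C@H]4C[C@@]1(C)O | target

Total step count: 18. Longest linear sequence: 18 steps (1 to 29); 13 and 15 are bought.

Steps most likely to fail

Step 4. The oxypalladation may be slow because the vinyl group sits next to the fully substituted C3, so that Wacker-type oxidation, β-hydride elimination or attack on the isopropenyl group could compete, and the 2,6-cis preference may erode. The fallback sets out from 3 and swaps oxypalladation for an oxa-Michael ring closure. Ozonolysis of the vinyl group of 3 (O3, CH2Cl2, −78 °C; Me2S) would give the α-silyloxy aldehyde F1. Wittig reaction with Ph3P=CHCO2Me would give the (E)-enoate F2. Isomerisation of the epoxide with Et2Al(tmp) (tmp = 2,2,6,6-tetramethylpiperidide; toluene, 0 °C, which spares the ester) would give the hydroxy enoate F3. Under KOt-Bu (cat.) in THF, F3 should close by reversible oxa-Michael addition to the thermodynamically preferred 2,6-cis oxane, which is 5, where the route is rejoined.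

Step 16. Acylation of the hindered tertiary C3 hydroxyl may be slower than enolisation or ketene formation from the activated acid, which would erode the C15 configuration, or slower than intermolecular anhydride formation. The fallback sets out from 24 and closes the lactone before C15 exists. Yamaguchi activation of the acrylic acid gives the mixed anhydride F4, which has no α-hydrogen and can be heated with DMAP until the α-methylene lactone F5 forms. C15 is then set on the rigid lactone by homogeneous hydrogenation of the exocyclic alkene (H2, Ru(OAc)2[(R)-BINAP] or its enantiomer, whichever matches the bias of the ring; a known reaction type for α-methylene lactones). This gives 27, where the route is rejoined.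

Step 17. Facial selectivity may be poor or reversed: if the oxonene reacts through its other planar-chiral conformer, osmylation would give the 6,7-bis-epimeric diol. The fallback sets out from 27 and builds the diol on the Z isomer instead. Thiyl-radical equilibration (PhSH, AIBN, benzene, 80 °C) should convert 27 into the more stable Z lactone F6. Dihydroxylation (OsO4, N-methylmorpholine N-oxide) from the exposed outer face should give the cis-diol F7, in which C7 is correct and C6 is epimeric. Oxidation of the secondary alcohol (Dess–Martin periodinane) gives the 7-hydroxy 6-ketone F8. Reduction with NaBH4 (MeOH, −40 °C; non-chelating, Felkin–Anh attack from the outer face) should give 28, where the route is rejoined.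

Further compounds
F1 | step 4 | (2S)-2-(tert-butyldimethylsilyloxy)-4-[(2S)-3,3-dimethyloxiran-2-yl]-2-methylbutanal | CC1(C)O[C@H]1CC[C@](C)(O[Si](C)(C)C(C)(C)C)C=O
F2 | step 4 | methyl (2E,4S)-4-(tert-butyldimethylsilyloxy)-6-[(2S)-3,3-dimethyloxiran-2-yl]-4-methylhex-2-enoate | CC1(C)O[C@H]1CC[C@](C)(O[Si](C)(C)C(C)(C)C)/C=C/C(=O)OC
F3 | step 4 | methyl (2E,4S,7S)-4-(tert-butyldimethylsilyloxy)-7-hydroxy-4,8-dimethylnona-2,8-dienoate | CC(=C)[C@@H](O)CC[C@](C)(O[Si](C)(C)C(C)(C)C)/C=C/C(=O)OC
F4 | step 16 | 2,4,6-trichlorobenzoic mixed anhydride of 24 | C/C1=C\CC[C@](C)(O)[C@H]2O[C@@H](C1)[C@H]3[C@@H]2[C@@H](CC[C@@]3(C)OC(C)=O)C(=C)C(=O)OC(=O)c4c(Cl)cc(Cl)cc4Cl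
F5 | step 16 | α-methylene lactone (27 with C15=CH2 in place of C15H–CH3) | C/C1=C\CC[C@]2(C)OC(=O)C(=C)[C@@H]3CC[C@@](C)(OC(C)=O)[C@@H]4[C@H]3[C@@H]2O[C@H]4C1
F6 | step 17 | (6Z) isomer of 27 | C/C1=C/CC[C@]2(C)OC(=O)[C@H](C)[C@@H]3CC[C@@](C)(OC(C)=O)[C@@H]4[C@H]3[C@@H]2O[C@H]4C1
F7 | step 17 | (6S,7R)-6,7-diol (6-epimer of 28) | O[C@H]1CC[C@]2(C)OC(=O)[C@H](C)[C@@H]3CC[C@@](C)(OC(C)=O)[C@@H]4[C@H]3[C@@H]2O[C@H]4C[C@@]1(C)O
F8 | step 17 | (7R)-7-hydroxy 6-ketone (6-oxo analogue of 28) | O=C1CC[C@]2(C)OC(=O)[C@H](C)[C@@H]3CC[C@@](C)(OC(C)=O)[C@@H]4[C@H]3[C@@H]2O[C@H]4C[C@@]1(C)O
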